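Following one molecule of L was the easy step. It meets G and becomes Q, then Q may go on to E, and I took both steps as running back. The decision at 25 h hangs on where that molecule is found.

| flask | L | J | X | temperature | remark | time |
|---|---|---|---|---|---|---|
| ochre | 0.10 M | 1 equiv | 15 mM (held) | 100 °C | the very flask that is asked about, followed so far |  |
| teal | 0.050 M | 1 equiv | 15 mM (held) | 85 °C | run made earlier |  |
| flask | 0.10 M | 1.00 equiv | 15 mM (held) | 100 °C |  | 25 h |

| run | time / min | Q / % |
|---|---|---|
| ochre | 240 | 36.5 |
| ochre | 480 | 33.0 |
| ochre | 720 | 29.4 |
| ochre | 900 | 27.3 |
| teal | 40.0 | 9.8 |
| teal | 80.0 | 18.6 |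
| teal | 120 | 25.0 |
| teal | 180 | 32.8 |

(readings scatter by 0.3 percentage points)

- Tuesday's: at 25 h raise the temperature by 15 K, then wait 12 h
- Wednesday's: at 25 h take out 90% of the Q then present, then wait 12 h
- Sunday's: at 25 h add L, 50.0% of the amount charged, then wait 12 h
- Monday's: change nothing and wait 12 h more

- at the start none of G is dissolved
- Q that was removed still counts
- the earlier runs were read with a standard deviation of 0.3 percentage points
- on the list of suspects stand: L + G <-> Q; J + G -> D; Q <-> E; X <-> G
- additions bring no volume worth counting

* Q, in percent of the L first charged, at 25 h
* which option adds most Q ("none" when 2 percentage points or less is all one gets) (Tuesday's / Wednesday's / Sunday's / Monday's / none)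
* Q present, with what was taken out counted in, in percent of the L first charged, after Tuesday's
* Q present, with what was taken out counted in, in percent of the L first charged, after Wednesday's

The chance of finding the molecule as Q, once X holds G and the flask has stopped moving, is a fraction of the charge; this is thermodynamic control. Ochre Q fell 3.5 percentage points over the 240 min between its first two readings and 2.1 points over the 180 min between its last two, a slowing that the scatter of 0.3 points leaves uncertain. So I took the last ochre reading, 27.3%, as my estimate of s, the standing share, and committed to Q near it at 25 h.

Then the options reckon themselves, if 12 h is enough to stand again. Sunday's enlarges the pool, and s of the addition adds 14 points. Wednesday's takes out 90% of s, and the smaller pool returns to share s, so it adds 18 points, which makes 45.3% in total. Wednesday's beats Sunday's while s stays under the break-even share 44.4%, and my s lay below that. So I chose Wednesday's. I expected no gain from Monday's. Tuesday's moves s itself, and the teal run, still rising at its last reading, shows no standing share, so I put no figure on it.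

The forecast gave 21.2% at 25 h, 8% after Tuesday's and 29% after Wednesday's, and chose Sunday's: “Sunday's: about 30, narrowly best”.

The flask gave 26.4% at 25 h, and Wednesday's won, with 43.6%, against 34.9% after Tuesday's. Ten times as long changed Q by little, and it stood at 26.3%. The rule's 18 points compares with 17 points for Wednesday's, and its 14 points with 14 points for Sunday's.

    L + G ⇌ Q (K = 110 /M, k = 0.00740 /M/s, Ea = 56.0 kJ/mol, ΔH = −4.00 kJ/mol)
    J + G → D (k = 0.0140 /M/s, Ea = 75.0 kJ/mol)
    Q ⇌ E (K = 2.20, k = 6.80 × 10⁻⁵ /s, Ea = 119 kJ/mol, ΔH = −47.0 kJ/mol)
    X ⇌ G, rate k4*(csat - [G]) (kL = 0.00600 /s)
    (constants at 100 °C)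

For the same flask stopped at 6.0 h, midway between the first two ochre readings, I took the excess of Q over s to shrink by a constant factor per unit time. Then s gives that excess as the geometric mean of the excesses at those readings, so Q should be 34.5%. The computed flask held 35.3%.

The numbers in the tables come from a simulation with constants of no real substance; scatter was added.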